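**Atom labels used throughout:** spiro carbon C1; ring A C1–C10(=O)–C11(prenyl)2–C12(OH)=C13(acyl)–C14(=O); ring B C1–C2H2–C3H–C4H–C5(CH3)(OH)–C6H2; ring C C3–C9(CH3)(OH)–C8H2–C7H2–C4.

## Analysis of the target

- The target is a spiro compound. Ring A is an enolised 2-acylcyclohexane-1,3,5-trione (a dearomatised acylphloroglucinol) with two prenyl groups on C11 and a 3-methylbutanoyl group on C13. It shares the quaternary carbon C1 with ring B of a trans-fused hydrindane (rings B and C).
- There are five stereocentres: C1 (S in the tautomer drawn), C3 (S), C4 (R), C5 (S) and C9 (R). H3 and H4 are trans. The C9 hydroxyl lies on the face of ring C opposite to H3, so it is cis to C2. The C5 hydroxyl is axial on ring B, on the face of H3.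
- At C1 the two carbonyl arms differ only through the rest of ring A. C14, flanked by the acylated C13, is axial on ring B and syn to the C5 hydroxyl. C10, next to the diprenylated C11, is equatorial.
- Sensitive groups are the acidic β-triketone enol (O-alkylation, retro-Claisen cleavage), the prenyl groups (acid closes them onto the enol oxygen) and two tertiary alcohols that eliminate under strong acid.
- The hard points are the all-carbon spiro centre, two tertiary carbinols on different rings with no neighbouring function to direct them, and the trans ring fusion.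
- The strategy rests on one structural fact: C2, C3, C9, C8, C7, C4, C5, C6 and the two methyl groups are one unbroken linalool chain, with C9 as its carbinol carbon, and both chain ends (C2 and C6) are bonded to C1.
- A second feature is used afterwards: C14 and the C5 oxygen are 1,3-diaxial on ring B, so a lactone between them can set C5 and tell the two carboxyl carbons on C1 apart.

## Retrosynthetic reasoning

**Prenyl groups and silyl ether (17 ⇒ 16 ⇒ 14 + 15).** The Si–O bond at C9 and the two C11–CH2 bonds are cut first. Once ring A exists, C11 is its only carbon that still carries hydrogen between two carbonyls (C13 is acylated, C1 is quaternary), so a double C-alkylation with 15 has no regiochemical choice. Cutting here also keeps the acid-sensitive prenyl groups out of every earlier step. The forward reaction has to alkylate on carbon, twice, and not on oxygen.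

**Ring A (14 ⇒ 13 ⇒ 10 + 11, through 12).** Ring A is cut at C13–C14 and at C10–C11. Both carbonyl carbons on C1 return to the carboxyl level: C10 as a free acid, C14 as a γ-lactone onto the C5 oxygen in lactone acid 10. The lactone masks the C5 hydroxyl, distinguishes the two carboxyl groups (which fixes C1), and serves as the acyl donor for C13. Forward, the methyl-derived carbanion of the dianion of 11 must attack only the activated C10 carbonyl of 12. The central carbon of triketone 13 must then open the lactone.

**Lactone (10 ⇒ 9 ⇒ 8 ⇒ 7).** The C5–O bond is cut, with a C6–I bond as a temporary partner. In the trans-fused half-chair of diacid 8 only the pseudo-axial carboxyl can reach C5, and only from the face of H3. Lactonisation therefore creates C5 correctly and turns C1 into a stereocentre. Direct protonation of C5=C6 would be one step shorter, but strong acid endangers the tertiary C9 oxygen function. Halolactonisation to 9 followed by removal of the halogen avoids that.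

**Rings B and C (7 ⇒ 6).** The bonds C1–C2 and C3–C4 are cut together. This opens both carbocycles in one retro-[4+2] step and leaves an acyclic triene 6 whose ten-carbon backbone is that of 1. Any other cut of the hydrindane would need ring C or ring B to be made separately. The forward reaction has to give the trans ring fusion and the correct face of the vinyl group relative to C9.

**Triene (6 ⇒ 4 + 5; 4 ⇒ 3 ⇒ 2 ⇒ 1).** The C1=C6 double bond is cut by a Knoevenagel disconnection to enal 4 and malonate 5, which supplies C1, C10 and C14. Enal 4 comes from 1 by oxidation of the (E)-methyl group, through allylic alcohol 3. The carbinol is masked as silyl ether 2 beforehand, so that its oxygen can neither add to the dienyl malonate nor be lost on heating.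

## Alternatives that were turned down

**Alternative 1:** Ring A is disconnected at C10–C11 and C13–C14. In the forward step the methyl-derived carbanion of a diketone dianion is acylated by an activated C10 carboxyl, and the central carbanion of the triketone formed then opens a C14 lactone in the same flask. The product is A1, the spiro acylphloroglucinol without prenyl groups and with the C9 silyl ether.
- For it: eight carbons arrive at once, and the lactone fixes C1 and frees the C5 hydroxyl without a protecting group.
- Against it as the governing idea: it presupposes the tricyclic lactone acid with C3, C4, C5 and C9 already set, so it says nothing about the harder half of the molecule. Its second stage also pairs a stabilised carbanion with a hindered carbonyl.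
- Comparison: on ring A it is as strong as the chosen route, which ends with the same two bonds (steps 8 and 9; 14 is the same structure as A1), only split into two flasks. What the chosen strategy adds is an origin for rings B and C: both rings and two stereocentres in one step from a purchased ten-carbon chain.

**Alternative 2:** The bonds C4–C5 and C3–C2 are made on a preformed five-membered ring. An isopropenyl Grignard reagent adds to a cyclopentenone under a chiral copper–diphosphine catalyst, and the magnesium enolate is trapped at C3 by a methylidene malonate to give A2.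
- For it: the trans C3/C4 relationship is nearly guaranteed, because the electrophile enters anti to the new substituent. This is stronger than the chosen key step on that point. C1 is also already attached to C2.
- Against it: no ring is closed. The absolute configuration depends on a catalyst working on a five-membered enone with an alkenyl nucleophile. The C9 carbinol still has to come from methyl addition to a ketone in a molecule with an acidic malonate, where the new alkoxide sits cis to the malonate arm and can lactonise onto it. Ring B still needs the C1–C6 bond.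
- Comparison: stronger on ring fusion, weaker on step count and on the source of absolute configuration. The chosen strategy instead buys all ten carbons of rings B and C with C9 already configured. Alternative 2 is kept as the fallback to step 5.

**Alternative 3:** The C3–C9 bond is disconnected, closing ring C. A chiral phosphine-ligated copper hydride reduces a β,β-disubstituted enoate at C4, and the copper enolate at C3 adds to a tethered methyl ketone to give A3, with hydroxyl and ester cis.
- For it: the C9 carbinol and its relationship to C3 (hydroxyl cis to the carbon that becomes C2) come from a closed aldol transition state. This is better secured than the facial preference on which the chosen key step depends.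
- Against it: C4 is created in the hydride transfer, where the catalyst must cooperate with the resident centre of the silyloxyethyl side chain, and the aldol geometry does not itself deliver trans C3/C4. The product is only a monocyclic cyclopentane with C2 as an ester and C5 as a protected carbinol. Ester reduction, activation, malonate alkylation, oxidation, olefination and closure of ring B all remain.
- Comparison: stronger on C9, much weaker on step economy. The chosen strategy reaches the bicyclic core with C1 in place in five steps.

Key step: step 5

Remark on the chemistry: commercial (R)-(−)-linalool 1 is assumed to be enantiomerically pure, since its carbinol carbon (C9) is the only source of absolute configuration; enolised triketones are drawn in one tautomer.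

## Route

Step 1
Reactants: 1 (R)-(−)-linalool
Product: 2 triethyl{[(3R)-3,7-dimethylocta-1,6-dien-3-yl]oxy}silane
Conditions: Et3SiOTf, 2,6-lutidine, CH2Cl2, −78 → 0 °C
Reagents that add atoms: triethylsilyl trifluoromethanesulfonate, CC[Si](CC)(CC)OS(=O)(=O)C(F)(F)F
Why: Silylation of a tertiary alcohol with a silyl triflate and a hindered pyridine base; it masks the carbinol against conjugate addition to the later dienyl malonate and against elimination in the thermal step, and C9 is not touched.

Step 2
Reactants: 2 triethyl{[(3R)-3,7-dimethylocta-1,6-dien-3-yl]oxy}silane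
Product: 3 (2E,6R)-2,6-dimethyl-6-[(triethylsilyl)oxy]octa-2,7-dien-1-ol
Conditions: SeO2 (cat.), t-BuOOH, salicylic acid (cat.), CH2Cl2, rt
Reagents that add atoms: tert-butyl hydroperoxide, CC(C)(C)OO; selenium dioxide (oxygen carrier), O=[Se]=O
Why: SeO2 allylic oxidation (ene reaction, then [2,3]-sigmatropic shift), which on a gem-dimethyl trisubstituted alkene selects the (E)-methyl group and should give the (E)-allylic alcohol; the monosubstituted vinyl group is inert. Any enal formed by over-oxidation is the product of step 3 and is carried along.

Step 3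
Reactants: 3 (2E,6R)-2,6-dimethyl-6-[(triethylsilyl)oxy]octa-2,7-dien-1-ol
Product: 4 (2E,6R)-2,6-dimethyl-6-[(triethylsilyl)oxy]octa-2,7-dienal
Conditions: MnO2, CH2Cl2, rt
Reagents that add atoms: none
Why: MnO2 oxidation of a primary allylic alcohol to the enal; the silyl ether and the (E)-alkene are not affected.

Step 4
Reactants: 4 (2E,6R)-2,6-dimethyl-6-[(triethylsilyl)oxy]octa-2,7-dienal; 5 dimethyl malonate
Product: 6 dimethyl 2-{(2E,6R)-2,6-dimethyl-6-[(triethylsilyl)oxy]octa-2,7-dien-1-ylidene}propanedioate
Conditions: piperidine (cat.), AcOH (cat.), 4 Å MS, PhMe, 50 °C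
Reagents that add atoms: none
Why: Knoevenagel condensation through the piperidinium iminium ion of the enal; removal of water drives it to the dienyl malonate, and the (E)-C4=C5 geometry is not involved.

Step 5
Reactants: 6 dimethyl 2-{(2E,6R)-2,6-dimethyl-6-[(triethylsilyl)oxy]octa-2,7-dien-1-ylidene}propanedioate
Product: 7 dimethyl (1R,3aR,7aS)-1,4-dimethyl-1-[(triethylsilyl)oxy]-1,2,3,3a,7,7a-hexahydro-6H-indene-6,6-dicarboxylate (trans ring fusion)
Conditions: PhMe (0.02 M), BHT (cat.), sealed tube, 200 °C
Reagents that add atoms: none
Why: Thermal intramolecular Diels–Alder reaction of a 1,3,8-nonatriene to a hydrindene, the closest known type; the diene C1=C6–C5=C4 is the electron-poor partner and the vinyl group C2=C3 is unactivated, so heat alone drives it. The addition is concerted and suprafacial on both partners, C1 bonding to C2 and C4 to C3. Ring C (five-membered) closes through the three-carbon tether C7–C8–C9, which permits only the fused orientation; ring B (six-membered) is the cyclohexene of the [4+2] addition and keeps the C5=C6 double bond for step 6. C3 and C4 are the new stereocentres: their trans relationship comes from the (E)-C4=C5 geometry when the tether folds anti to the diene, the less strained arrangement for a three-atom tether. Their sense relative to C9 comes from the forming five-membered ring, which should place the C9 methyl group pseudo-equatorial and the smaller oxygen pseudo-axial beside the vinyl CH2, so that C2 ends cis to the C9 oxygen. The step thus needs trans over cis fusion and one face of the vinyl group; both rest on conformational preferences of the tether and not on a rigid element, so a separable mixture with 7 as main isomer is what should be planned for. The silyl ether keeps the C9 oxygen from adding to C4 and from eliminating at 200 °C, BHT suppresses radical polymerisation, and C1, with two identical esters, is not yet stereogenic.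

Step 6
Reactants: 7 dimethyl (1R,3aR,7aS)-1,4-dimethyl-1-[(triethylsilyl)oxy]-1,2,3,3a,7,7a-hexahydro-6H-indene-6,6-dicarboxylate
Product: 9 5-iodo-1,4-dimethyl-8-oxo-1-[(triethylsilyl)oxy]octahydro-1H-4,6-(epoxymethano)indene-6-carboxylic acid (iodolactone acid; lactone bridge on the face of 7a-H; iodine anti to the lactone oxygen), via hydrindene diacid 8 (not isolated)
Conditions: KOH, MeOH/H2O, 65 °C; CO2 to pH 8; I2, KI, THF/H2O, 0 °C → rt, dark; aq. KHSO4 work-up at 0 °C
Reagents that add atoms: potassium hydroxide (carboxyl oxygen), [K+].[OH-]; iodine, II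
Why: Saponification of the gem-diester gives the dicarboxylate of 8, and iodolactonisation then adds across C5=C6 in the anti sense: the pseudo-axial carboxylate attacks the tertiary C5 (Markovnikov; five-membered lactone within a 6-oxabicyclo[3.2.1]octanone) from the face of H3 while iodine becomes axial on C6. This sets C5 (oxygen axial, methyl equatorial) and makes C1 a stereocentre, because in the trans-fused half-chair only the carboxylate on that face can reach C5.

Step 7
Reactants: 9 5-iodo-1,4-dimethyl-8-oxo-1-[(triethylsilyl)oxy]octahydro-1H-4,6-(epoxymethano)indene-6-carboxylic acid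
Product: 10 1,4-dimethyl-8-oxo-1-[(triethylsilyl)oxy]octahydro-1H-4,6-(epoxymethano)indene-6-carboxylic acid (lactone acid; C14 is the lactone carbonyl; C10 the free acid)
Conditions: (Me3Si)3SiH, AIBN (cat.), PhMe, 80 °C
Reagents that add atoms: none
Why: Radical-chain dehalogenation: a silyl radical abstracts iodine and the secondary C6 radical takes hydrogen from the silane; lactone and acid are poor radical acceptors, so no rearrangement is expected, and C6 ceases to be a stereocentre.

Step 8
Reactants: 10 1,4-dimethyl-8-oxo-1-[(triethylsilyl)oxy]octahydro-1H-4,6-(epoxymethano)indene-6-carboxylic acid; 11 6-methylheptane-2,4-dione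
Product: 13 1-{1,4-dimethyl-8-oxo-1-[(triethylsilyl)oxy]octahydro-1H-4,6-(epoxymethano)inden-6-yl}-7-methyloctane-1,3,5-trione (triketone lactone), via lactone acyl imidazole 12 (not isolated)
Conditions: 1,1'-carbonyldiimidazole (CDI), THF, rt; then added to 11 (3 equiv) + LiN(iPr)2 (6 equiv), THF, −78 → −20 °C; AcOH quench
Reagents that add atoms: none
Why: Claisen-type acylation of a β-diketone dianion at its terminal, methyl-derived carbanion by an acyl imidazole; the acyl imidazole is far more electrophilic than the bridged lactone, so C10 is attacked first, and the triketone formed is protected as its enolate. The α-carboxy lactone 10 cannot decarboxylate, because its enol would be a bridgehead alkene (Bredt's rule).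

Step 9
Reactants: 13 1-{1,4-dimethyl-8-oxo-1-[(triethylsilyl)oxy]octahydro-1H-4,6-(epoxymethano)inden-6-yl}-7-methyloctane-1,3,5-trione
Product: 14 (1'R,3a'R,4'S,7a'S)-4'-hydroxy-1',4'-dimethyl-3-(3-methylbutanoyl)-1'-[(triethylsilyl)oxy]octahydrospiro[cyclohexane-1,6'-indene]-2,4,6-trione (enol form; C14 on the face of the C5 hydroxyl)
Conditions: KOtBu (2.5 equiv), THF, 0 °C → rt; AcOH quench
Reagents that add atoms: none
Why: Intramolecular Claisen (Dieckmann-type) condensation in the acylphloroglucinol-forming mode known for 3,5,7-triketo esters: the C13 carbanion of the triketone dianion adds to the lactone carbonyl C14 (six-membered ring), the C5 alkoxide leaves, and the β-triketone anion formed is the thermodynamic sink. Because C14 was the axial carboxyl tied to C5, the spiro centre C1 emerges with C14 syn to the C5 hydroxyl; no stereocentre is touched.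

Step 10
Reactants: 14 (1'R,3a'R,4'S,7a'S)-4'-hydroxy-1',4'-dimethyl-3-(3-methylbutanoyl)-1'-[(triethylsilyl)oxy]octahydrospiro[cyclohexane-1,6'-indene]-2,4,6-trione; 15 1-bromo-3-methylbut-2-ene
Product: 16 (1'R,3a'R,4'S,7a'S)-4'-hydroxy-1',4'-dimethyl-3-(3-methylbutanoyl)-5,5-bis(3-methylbut-2-en-1-yl)-1'-[(triethylsilyl)oxy]octahydrospiro[cyclohexane-1,6'-indene]-2,4,6-trione (4-enol)
Conditions: NaOMe (3.2 equiv), 15 (2.4 equiv), MeOH, 0 °C → rt
Reagents that add atoms: none
Why: Double C-alkylation of a cyclic β-triketone, as in the preparation of gem-diprenylated acylphloroglucinols; C11 is the only ring carbon with hydrogen between two carbonyls, the protic solvent favours C- over O-alkylation, and tertiary alcohols are not alkylated under these conditions.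

Step 11
Reactants: 16 (1'R,3a'R,4'S,7a'S)-4'-hydroxy-1',4'-dimethyl-3-(3-methylbutanoyl)-5,5-bis(3-methylbut-2-en-1-yl)-1'-[(triethylsilyl)oxy]octahydrospiro[cyclohexane-1,6'-indene]-2,4,6-trione
Product: 17 CNP0198642.2, (1'R,3a'R,4'S,7a'S)-1',4'-dihydroxy-1',4'-dimethyl-3-(3-methylbutanoyl)-5,5-bis(3-methylbut-2-en-1-yl)octahydrospiro[cyclohexane-1,6'-indene]-2,4,6-trione as its 4-enol (spiro carbon S as drawn)
Conditions: HF·pyridine, pyridine, THF, 0 °C → rt
Reagents that add atoms: none
Why: Fluoride cleavage of the tertiary triethylsilyl ether; buffered HF·pyridine avoids the strong acid that would close a prenyl group onto the enol oxygen or ionise the tertiary carbinols.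

## Compound list

1 | (R)-(−)-linalool, (3R)-3,7-dimethylocta-1,6-dien-3-ol | C=C[C@](C)(O)CCC=C(C)C | starting material
2 | triethyl{[(3R)-3,7-dimethylocta-1,6-dien-3-yl]oxy}silane | C=C[C@](C)(O[Si](CC)(CC)CC)CCC=C(C)C | intermediate
3 | (2E,6R)-2,6-dimethyl-6-[(triethylsilyl)oxy]octa-2,7-dien-1-ol | C=C[C@](C)(O[Si](CC)(CC)CC)CC/C=C(\C)CO | intermediate
4 | (2E,6R)-2,6-dimethyl-6-[(triethylsilyl)oxy]octa-2,7-dienal | C=C[C@](C)(O[Si](CC)(CC)CC)CC/C=C(\C)C=O | intermediate
5 | dimethyl malonate (dimethyl propanedioate) | COC(=O)CC(=O)OC | starting material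
6 | dimethyl 2-{(2E,6R)-2,6-dimethyl-6-[(triethylsilyl)oxy]octa-2,7-dien-1-ylidene}propanedioate | COC(=O)C(C(=O)OC)=C/C(C)=C/CC[C@@](C)(O[Si](CC)(CC)CC)C=C | intermediate
7 | dimethyl (1R,3aR,7aS)-1,4-dimethyl-1-[(triethylsilyl)oxy]-1,2,3,3a,7,7a-hexahydro-6H-indene-6,6-dicarboxylate, trans ring fusion | COC(=O)C2(C(=O)OC)C[C@H]3[C@@H](CC[C@@]3(C)O[Si](CC)(CC)CC)C(C)=C2 | intermediate
8 | (1R,3aR,7aS)-1,4-dimethyl-1-[(triethylsilyl)oxy]-1,2,3,3a,7,7a-hexahydro-6H-indene-6,6-dicarboxylic acid | OC(=O)C2(C(=O)O)C[C@H]3[C@@H](CC[C@@]3(C)O[Si](CC)(CC)CC)C(C)=C2 | intermediate (not isolated)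
9 | 5-iodo-1,4-dimethyl-8-oxo-1-[(triethylsilyl)oxy]octahydro-1H-4,6-(epoxymethano)indene-6-carboxylic acid; trans ring fusion, silyloxy group opposite to 7a-H, lactone bridge on the face of 7a-H, iodine anti to the lactone oxygen | O=C(O)[C@@]12C[C@H]3[C@@H](CC[C@@]3(C)O[Si](CC)(CC)CC)[C@](C)([C@@H]2I)OC1=O | intermediate
10 | 1,4-dimethyl-8-oxo-1-[(triethylsilyl)oxy]octahydro-1H-4,6-(epoxymethano)indene-6-carboxylic acid; same configuration as 9 without iodine | O=C(O)[C@@]12C[C@H]3[C@@H](CC[C@@]3(C)O[Si](CC)(CC)CC)[C@](C)(C2)OC1=O | intermediate
11 | 6-methylheptane-2,4-dione | CC(C)CC(=O)CC(C)=O | starting material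
12 | (1H-imidazol-1-yl){1,4-dimethyl-8-oxo-1-[(triethylsilyl)oxy]octahydro-1H-4,6-(epoxymethano)inden-6-yl}methanone; configuration as 10 | O=C(n4ccnc4)[C@@]12C[C@H]3[C@@H](CC[C@@]3(C)O[Si](CC)(CC)CC)[C@](C)(C2)OC1=O | intermediate (not isolated)
13 | 1-{1,4-dimethyl-8-oxo-1-[(triethylsilyl)oxy]octahydro-1H-4,6-(epoxymethano)inden-6-yl}-7-methyloctane-1,3,5-trione; configuration as 10 | CC(C)CC(=O)CC(=O)CC(=O)[C@@]12C[C@H]3[C@@H](CC[C@@]3(C)O[Si](CC)(CC)CC)[C@](C)(C2)OC1=O | intermediate
14 | (1'R,3a'R,4'S,7a'S)-4'-hydroxy-1',4'-dimethyl-3-(3-methylbutanoyl)-1'-[(triethylsilyl)oxy]octahydrospiro[cyclohexane-1,6'-indene]-2,4,6-trione, enol form, C14 syn to the C5 hydroxyl | CC(C)CC(=O)C1=C(O)C=C(O)[C@@]2(C[C@H]3[C@@H](CC[C@@]3(C)O[Si](CC)(CC)CC)[C@@](C)(O)C2)C1=O | intermediate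
15 | 1-bromo-3-methylbut-2-ene (prenyl bromide) | CC(C)=CCBr | starting material
16 | (1'R,3a'R,4'S,7a'S)-4'-hydroxy-1',4'-dimethyl-3-(3-methylbutanoyl)-5,5-bis(3-methylbut-2-en-1-yl)-1'-[(triethylsilyl)oxy]octahydrospiro[cyclohexane-1,6'-indene]-2,4,6-trione, 4-enol | CC(C)=CCC1(CC=C(C)C)C(=O)[C@@]2(C[C@H]3[C@@H](CC[C@@]3(C)O[Si](CC)(CC)CC)[C@@](C)(O)C2)C(=O)C(C(=O)CC(C)C)=C1O | intermediate
17 | CNP0198642.2, (1'R,3a'R,4'S,7a'S)-1',4'-dihydroxy-1',4'-dimethyl-3-(3-methylbutanoyl)-5,5-bis(3-methylbut-2-en-1-yl)octahydrospiro[cyclohexane-1,6'-indene]-2,4,6-trione, 4-enol, spiro carbon S | CC(C)=CCC1(CC=C(C)C)C(=O)[C@@]2(C[C@H]3[C@@H](CC[C@@]3(C)O)[C@@](C)(O)C2)C(=O)C(C(=O)CC(C)C)=C1O | target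

## Step count and least certain steps

Total: 11 steps. Longest linear sequence: 11 steps (1 to 17); 5, 11 and 15 are purchased.

**Step 5 (key step).**
- What may go wrong: the tether may fold through the syn arrangement (cis ring fusion), or the diene may add to the other face of the vinyl group, because neither preference is held by a rigid element. The cycloaddition may also be slow, since the diene terminus carries a cis ester and the alkene is unactivated, which leaves time for thermal decomposition.
- Fallback: it sets out from 5 and comes back at 10, building ring C first.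
  - 5 is condensed with paraformaldehyde (Cu(OAc)2, KOAc, AcOH) and cracked to dimethyl 2-methylidenepropanedioate F1.
  - Isopropenylmagnesium bromide is added to cyclopent-2-enone under CuBr·SMe2 and a chiral ferrocenyl diphosphine, and the magnesium enolate is trapped with F1. This gives dimethyl 2-{[(1S,5R)-2-oxo-5-(prop-1-en-2-yl)cyclopentyl]methyl}propanedioate F2 (the same compound as A2), with C3/C4 trans by anti approach.
  - Excess MeMgBr/CeCl3 at −78 °C, with the malonate carried as its enolate, adds to the ketone anti to the neighbouring side chain. This gives dimethyl 2-{[(1S,2R,5R)-2-hydroxy-2-methyl-5-(prop-1-en-2-yl)cyclopentyl]methyl}propanedioate F3, which is silylated (Et3SiOTf, 2,6-lutidine) to its triethylsilyl ether F4.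
  - Mn(OAc)3·2H2O (trivalent manganese) with Cu(OAc)2 in EtOH at 60 °C closes ring B by 6-endo attack of the malonyl radical on the isopropenyl CH2. Oxidative elimination then gives dimethyl 1-methyl-4-methylidene-1-[(triethylsilyl)oxy]octahydro-6H-indene-6,6-dicarboxylate F5; any endocyclic isomer formed is 7 itself.
  - Saponification as in step 6 gives the diacid F6. Iodolactonisation puts the axial carboxylate on C5 and iodine on the former methylidene carbon, giving the iodomethyl lactone acid F7. Reduction with (Me3Si)3SiH returns 10.
  - The weak point of this fallback is the enantioselectivity of the first coupling.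

**Step 9.**
- What may go wrong: addition of the stabilised C13 carbanion to the hindered, neopentyl-type lactone carbonyl may be slow or reversible. Aldol closure of the isovaleryl α-carbon onto C10, or retro-Claisen cleavage of the side chain, could then take over.
- Fallback: it sets out from 12 (made from 10 as in step 8) and comes back at 14. The reactive enolate is used on the hindered carbonyl and the stabilised carbanion on an unhindered ester.
  - 12 is treated with the magnesium salt of monomethyl malonate, Mg(O2CCH2CO2Me)2, in THF (decarboxylative Claisen acylation). This gives the β-keto ester methyl 3-{1,4-dimethyl-8-oxo-1-[(triethylsilyl)oxy]octahydro-1H-4,6-(epoxymethano)inden-6-yl}-3-oxopropanoate F8.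
  - Excess kinetic lithium enolate of 4-methylpentan-2-one (LiN(iPr)2, THF, −78 → 0 °C; F8 carried as its enolate) opens the lactone at C14. This gives the triketo ester F9, with the C5 hydroxyl free and the diketone chain on C14.
  - Mg(OMe)2 in MeOH then closes C13 onto the ester carbon, which becomes C12, and gives 14.

**Step 10.**
- What may go wrong: alkylation on the enolate oxygen, or a stop after one prenyl group, because the second alkylation creates a quaternary carbon next to the spiro centre.
- Fallback: it sets out from 14 and comes back at 16. Tsuji–Trost diallylation with allyl methyl carbonate and Pd(PPh3)4 (zerovalent palladium) in THF, which strongly favours carbon, gives the 5,5-diallyl compound F10. Cross-metathesis with 2-methylbut-2-ene and the second-generation Grubbs catalyst (CH2Cl2, 40 °C) converts both allyl groups into prenyl groups and gives 16.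

**Step 4.**
- What may go wrong: conjugate addition of the malonate to the enal or to the product, which iminium activation also promotes, and slow condensation of an α-branched enal.
- Fallback: it sets out from 3 and comes back at 6, making C1=C6 by olefination instead of condensation. Appel bromination of 3 (CBr4, PPh3, 2,6-lutidine) gives the allylic bromide F11. PPh3 in MeCN gives the phosphonium bromide F12. Its ylide (NaN(SiMe3)2, THF, −78 °C) reacts with dimethyl 2-oxopropanedioate in a Wittig reaction to give 6.

## Further compounds

F1 | step 5 | dimethyl 2-methylidenepropanedioate | COC(=O)C(=C)C(=O)OC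
F2 | step 5 | dimethyl 2-{[(1S,5R)-2-oxo-5-(prop-1-en-2-yl)cyclopentyl]methyl}propanedioate (trans) | COC(=O)C(C(=O)OC)C[C@H]1[C@@H](CCC1=O)C(C)=C
F3 | step 5 | dimethyl 2-{[(1S,2R,5R)-2-hydroxy-2-methyl-5-(prop-1-en-2-yl)cyclopentyl]methyl}propanedioate | COC(=O)C(C(=O)OC)C[C@H]1[C@@H](CC[C@@]1(C)O)C(C)=C
F4 | step 5 | dimethyl 2-{[(1S,2R,5R)-2-methyl-5-(prop-1-en-2-yl)-2-[(triethylsilyl)oxy]cyclopentyl]methyl}propanedioate | COC(=O)C(C(=O)OC)C[C@H]1[C@@H](CC[C@@]1(C)O[Si](CC)(CC)CC)C(C)=C
F5 | step 5 | dimethyl (1R,3aR,7aS)-1-methyl-4-methylidene-1-[(triethylsilyl)oxy]octahydro-6H-indene-6,6-dicarboxylate | COC(=O)C2(C(=O)OC)C[C@H]3[C@@H](CC[C@@]3(C)O[Si](CC)(CC)CC)C(=C)C2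
F6 | step 5 | (1R,3aR,7aS)-1-methyl-4-methylidene-1-[(triethylsilyl)oxy]octahydro-6H-indene-6,6-dicarboxylic acid | OC(=O)C2(C(=O)O)C[C@H]3[C@@H](CC[C@@]3(C)O[Si](CC)(CC)CC)C(=C)C2
F7 | step 5 | 4-(iodomethyl)-1-methyl-8-oxo-1-[(triethylsilyl)oxy]octahydro-1H-4,6-(epoxymethano)indene-6-carboxylic acid, configuration as 10 | O=C(O)[C@@]12C[C@H]3[C@@H](CC[C@@]3(C)O[Si](CC)(CC)CC)[C@](CI)(C2)OC1=O
F8 | step 9 | methyl 3-{1,4-dimethyl-8-oxo-1-[(triethylsilyl)oxy]octahydro-1H-4,6-(epoxymethano)inden-6-yl}-3-oxopropanoate, configuration as 10 | COC(=O)CC(=O)[C@@]12C[C@H]3[C@@H](CC[C@@]3(C)O[Si](CC)(CC)CC)[C@](C)(C2)OC1=O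
F9 | step 9 | methyl 3-{4-hydroxy-1,4-dimethyl-6-(5-methyl-3-oxohexanoyl)-1-[(triethylsilyl)oxy]octahydro-1H-inden-6-yl}-3-oxopropanoate, diketone chain on the face of the C5 hydroxyl | COC(=O)CC(=O)[C@@]2(C[C@H]3[C@@H](CC[C@@]3(C)O[Si](CC)(CC)CC)[C@@](C)(O)C2)C(=O)CC(=O)CC(C)C
F10 | step 10 | (1'R,3a'R,4'S,7a'S)-4'-hydroxy-1',4'-dimethyl-3-(3-methylbutanoyl)-5,5-di(prop-2-en-1-yl)-1'-[(triethylsilyl)oxy]octahydrospiro[cyclohexane-1,6'-indene]-2,4,6-trione, 4-enol | C=CCC1(CC=C)C(=O)[C@@]2(C[C@H]3[C@@H](CC[C@@]3(C)O[Si](CC)(CC)CC)[C@@](C)(O)C2)C(=O)C(C(=O)CC(C)C)=C1O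
F11 | step 4 | {[(3R,6E)-8-bromo-3,7-dimethylocta-1,6-dien-3-yl]oxy}triethylsilane | C=C[C@](C)(O[Si](CC)(CC)CC)CC/C=C(\C)CBr
F12 | step 4 | {(2E,6R)-2,6-dimethyl-6-[(triethylsilyl)oxy]octa-2,7-dien-1-yl}triphenylphosphonium bromide | C=C[C@](C)(O[Si](CC)(CC)CC)CC/C=C(\C)C[P+](c1ccccc1)(c1ccccc1)c1ccccc1.[Br-]
A1 | alternative 1 | spiro acylphloroglucinol without prenyl groups, C9 triethylsilyl ether (same structure as 14) | CC(C)CC(=O)C1=C(O)C=C(O)[C@@]2(C[C@H]3[C@@H](CC[C@@]3(C)O[Si](CC)(CC)CC)[C@@](C)(O)C2)C1=O
A2 | alternative 2 | dimethyl 2-{[(1S,5R)-2-oxo-5-(prop-1-en-2-yl)cyclopentyl]methyl}propanedioate (trans) | COC(=O)C(C(=O)OC)C[C@H]1[C@@H](CCC1=O)C(C)=C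
A3 | alternative 3 | methyl 2-hydroxy-2-methyl-5-[1-(tert-butyldimethylsilyloxy)ethyl]cyclopentane-1-carboxylate, hydroxyl and ester cis | COC(=O)[C@H]1C(CC[C@@]1(C)O)C(C)O[Si](C)(C)C(C)(C)C
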